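**Retrosynthetic overview**
1. The ten-membered ring is closed last by ring-closing metathesis (C4 isopropenyl + C5 vinyl → Z-C4=C5) on an open-chain diene that already carries the 1,10-oxirane (Shi epoxidation).
2. The C3 and C8 esters come from acids 32 and 25; the γ-lactone forms when the freed C6-OH closes onto the C12 methyl ester.
3. Key late union: indium Barbier allylation making C7–C8 from aldehyde 12 (C8–C10, C1–C4, C14, C15) and allyl bromide 22 (C5–C7, C11–C13); it sets C7 and C8.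
4. 12 comes from methacrolein, propargyl bromide and oxirane; 22 from acrolein and methyl propiolate; 25 from tiglyl alcohol by Sharpless epoxidation.
5. Ring order: side-chain oxirane (in 25) → γ-lactone (step 18) → 1,10-oxirane (step 20) → carbocycle (step 21).

Assumption: locants C1–C15 in the text are the germacrane numbering of the target (C12 lactone carbonyl on O6, C13 exocyclic methylene, C14 on C10, C15 on C4); (2E)-2-methylbut-2-en-1-ol and (2R)-2-methylbutanoic acid are bought as such.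

**Aldehyde fragment**

Step 1
Reactants: 1 methacrolein; 2 propargyl bromide
Product: 4 rac-2-methylhex-1-en-5-yn-3-ol, via allenylzinc bromide 3 (not isolated)
Conditions: Zn dust, THF/sat. aq NH4Cl, 0 °C to rt
Reagents that add atoms: none
Why: Zinc inserts into the C–Br bond and the allenylzinc adds to the aldehyde by an SE2′ Barbier propargylation, giving the racemic homopropargylic alcohol.

Step 2
Reactants: 4 rac-2-methylhex-1-en-5-yn-3-ol
Product: 5 (3S)-2-methylhex-1-en-5-yn-3-ol
Conditions: Ti(OiPr)4, D-(−)-DIPT, t-BuOOH (0.6 equiv), 4 Å MS, CH2Cl2, −20 °C; unreacted alcohol recovered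
Reagents that add atoms: none
Why: Sharpless kinetic resolution: with D-(−)-DIPT the (R)-enantiomer of this secondary allylic alcohol is epoxidised much faster, so the (S)-alcohol (later C3) is recovered in high ee at about 55–60 % conversion.

Step 3
Reactants: 5 (3S)-2-methylhex-1-en-5-yn-3-ol
Product: 6 tert-butyldimethyl{[(3S)-2-methylhex-1-en-5-yn-3-yl]oxy}silane
Conditions: TBSCl, imidazole, DMF, rt
Reagents that add atoms: tert-butyldimethylsilyl chloride, CC(C)(C)[Si](C)(C)Cl
Why: Standard silylation of a secondary alcohol, with no change at the stereocentre.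

Step 4
Reactants: 6 tert-butyldimethyl{[(3S)-2-methylhex-1-en-5-yn-3-yl]oxy}silane; 7 oxirane
Product: 9 (6S)-6-[(tert-butyldimethylsilyl)oxy]-7-methyloct-7-en-3-yn-1-ol, via lithium acetylide 8 (not isolated)
Conditions: n-BuLi, THF, −78 °C; BF3·OEt2; then 7, −78 °C
Reagents that add atoms: none
Why: BF3-assisted opening of oxirane by the lithium acetylide (Yamaguchi alkynylation) adds C9–C8 and leaves the free primary hydroxyl that directs step 5.

Step 5
Reactants: 9 (6S)-6-[(tert-butyldimethylsilyl)oxy]-7-methyloct-7-en-3-yn-1-ol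
Product: 10 (3Z,6S)-6-[(tert-butyldimethylsilyl)oxy]-7-methyl-3-(tributylstannyl)octa-3,7-dien-1-ol
Conditions: [Cp*RuCl]4 (2.5 mol %), Bu3SnH, CH2Cl2, rt
Reagents that add atoms: tributyltin hydride, CCCC[SnH](CCCC)CCCC
Why: Ruthenium-catalysed trans-hydrostannation in which the free hydroxyl hydrogen-bonds to the Ru–Cl unit and steers tin to the proximal alkyne carbon (C10), while H adds anti at C1 so that C9 and C2 end up trans.

Step 6
Reactants: 10 (3Z,6S)-6-[(tert-butyldimethylsilyl)oxy]-7-methyl-3-(tributylstannyl)octa-3,7-dien-1-ol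
Product: 11 (3E,6S)-6-[(tert-butyldimethylsilyl)oxy]-3,7-dimethylocta-3,7-dien-1-ol
Conditions: MeI, Pd(PPh3)4 (5 mol %), copper thiophene-2-carboxylate Cu(O2CC4H3S), [Bu4N][Ph2PO2], DMF, rt
Reagents that add atoms: iodomethane, CI
Why: Copper-assisted Stille cross-coupling replaces tin by methyl (C14) with retention, giving the E-trisubstituted C1=C10 olefin.

Step 7
Reactants: 11 (3E,6S)-6-[(tert-butyldimethylsilyl)oxy]-3,7-dimethylocta-3,7-dien-1-ol
Product: 12 (3E,6S)-6-[(tert-butyldimethylsilyl)oxy]-3,7-dimethylocta-3,7-dienal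
Conditions: Dess–Martin periodinane, NaHCO3, CH2Cl2, 0 °C; used crude
Reagents that add atoms: none
Why: Buffered Dess–Martin oxidation gives the β,γ-unsaturated aldehyde without moving the olefin into conjugation.

**Allyl bromide fragment**

Step 8
Reactants: 13 methyl propiolate; 14 acrolein
Product: 16 rac-methyl 4-hydroxyhex-5-en-2-ynoate, via lithiated methyl propiolate 15 (not isolated)
Conditions: LiN(iPr)2, THF, −78 °C; then 14
Reagents that add atoms: none
Why: 1,2-Addition of the lithium acetylide to acrolein at low temperature gives the racemic propargylic/allylic alcohol.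

Step 9
Reactants: 16 rac-methyl 4-hydroxyhex-5-en-2-ynoate
Product: 18 rac-methyl (2Z)-4-hydroxy-2-iodohexa-2,5-dienoate, via cyclic alkenylaluminate 17 (not isolated)
Conditions: NaAlH2(OCH2CH2OMe)2, THF, −72 °C; then I2, −72 to 0 °C
Reagents that add atoms: iodine, II
Why: Hydroxyl-directed trans-hydroalumination places aluminium on the ester-bearing carbon cis to the carbinol in a five-membered aluminate, and iodinolysis with retention gives the (Z)-α-iodo enoate (ester trans to C6).

Step 10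
Reactants: 18 rac-methyl (2Z)-4-hydroxy-2-iodohexa-2,5-dienoate
Product: 19 methyl (2Z,4R)-4-hydroxy-2-iodohexa-2,5-dienoate
Conditions: Ti(OiPr)4, D-(−)-DIPT, t-BuOOH (0.6 equiv), 4 Å MS, CH2Cl2, −20 °C; unreacted alcohol recovered
Reagents that add atoms: none
Why: Sharpless kinetic resolution: with D-(−)-DIPT the (S)-enantiomer is epoxidised at its vinyl group faster (the iodo-enoate olefin is too electron-poor to react), leaving the (R)-alcohol that becomes C6.

Step 11
Reactants: 19 methyl (2Z,4R)-4-hydroxy-2-iodohexa-2,5-dienoate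
Product: 20 methyl (2Z,4R)-4-[(tert-butyldimethylsilyl)oxy]-2-iodohexa-2,5-dienoate
Conditions: TBSCl, imidazole, DMF, rt
Reagents that add atoms: tert-butyldimethylsilyl chloride, CC(C)(C)[Si](C)(C)Cl
Why: Standard silylation; the bulky silyl ether later controls the face of the allyl unit in step 16.

Step 12
Reactants: 20 methyl (2Z,4R)-4-[(tert-butyldimethylsilyl)oxy]-2-iodohexa-2,5-dienoate
Product: 21 methyl (2E,4R)-4-[(tert-butyldimethylsilyl)oxy]-2-(hydroxymethyl)hexa-2,5-dienoate
Conditions: Bu3SnCH2OH, Pd(PPh3)4 (5 mol %), 1,4-dioxane, 80 °C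
Reagents that add atoms: (tributylstannyl)methanol, CCCC[Sn](CCCC)(CCCC)CO
Why: Stille coupling of the α-iodo enoate installs C13 as CH2OH with retention of geometry (the descriptor changes to E only because CH2OH ranks below CO2Me).

Step 13
Reactants: 21 methyl (2E,4R)-4-[(tert-butyldimethylsilyl)oxy]-2-(hydroxymethyl)hexa-2,5-dienoate
Product: 22 methyl (2Z,4R)-2-(bromomethyl)-4-[(tert-butyldimethylsilyl)oxy]hexa-2,5-dienoate
Conditions: CBr4, PPh3, CH2Cl2, 0 °C
Reagents that add atoms: tetrabromomethane, BrC(Br)(Br)Br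
Why: Appel bromination of the primary allylic alcohol gives the 2-(bromomethyl)acrylate-type bromide with CH2Br cis to C6.

**Epoxy acid**

Step 14
Reactants: 23 (2E)-2-methylbut-2-en-1-ol
Product: 24 [(2S,3S)-2,3-dimethyloxiran-2-yl]methanol
Conditions: Ti(OiPr)4 (cat.), L-(+)-DET, t-BuOOH, 4 Å MS, CH2Cl2, −20 °C
Reagents that add atoms: tert-butyl hydroperoxide, CC(C)(C)OO
Why: Sharpless asymmetric epoxidation with L-(+)-DET gives the (2S,3S)-epoxy alcohol, and the E-olefin geometry fixes the two methyl groups cis on the oxirane.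

Step 15
Reactants: 24 [(2S,3S)-2,3-dimethyloxiran-2-yl]methanol
Product: 25 (2R,3S)-2,3-dimethyloxirane-2-carboxylic acid
Conditions: RuCl3·xH2O (cat.), NaIO4, CCl4/MeCN/H2O, rt
Reagents that add atoms: water, O
Why: Catalytic RuO4 oxidation takes the primary alcohol to the acid through the aldehyde hydrate without touching the oxirane (C2 becomes R only through the priority change).

**Union and endgame**

Step 16
Reactants: 12 (3E,6S)-6-[(tert-butyldimethylsilyl)oxy]-3,7-dimethylocta-3,7-dienal; 22 methyl (2Z,4R)-2-(bromomethyl)-4-[(tert-butyldimethylsilyl)oxy]hexa-2,5-dienoate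
Product: 27 methyl (3R,4R,6E,9S)-9-[(tert-butyldimethylsilyl)oxy]-3-[(1R)-1-[(tert-butyldimethylsilyl)oxy]prop-2-en-1-yl]-4-hydroxy-6,10-dimethyl-2-methylideneundeca-6,10-dienoate, via allylindium 26 (not isolated)
Conditions: In powder, THF/H2O (1:1), rt
Reagents that add atoms: none
Why: Indium Barbier allylation through a closed six-membered transition state: γ-attack of the (Z)-allyl unit gives the 7,8-syn relationship (C8 R), and the aldehyde approaches C7 anti to the C6 silyloxy group with C6–H held in the allyl plane by allylic 1,3-strain (C7 R).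

Step 17
Reactants: 27 the hydroxy ester of step 16; 25 (2R,3S)-2,3-dimethyloxirane-2-carboxylic acid
Product: 29 methyl (3R,4R,6E,9S)-9-[(tert-butyldimethylsilyl)oxy]-3-[(1R)-1-[(tert-butyldimethylsilyl)oxy]prop-2-en-1-yl]-4-{[(2R,3S)-2,3-dimethyloxirane-2-carbonyl]oxy}-6,10-dimethyl-2-methylideneundeca-6,10-dienoate, via mixed anhydride 28 (not isolated)
Conditions: 2,4,6-Cl3C6H2COCl, Et3N, THF, rt; then 27, DMAP, PhMe, rt
Reagents that add atoms: none
Why: Yamaguchi esterification couples the hindered, non-enolisable epoxy acid to the C8 hydroxyl without touching either stereocentre.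

Step 18
Reactants: 29 the bis-silyl diester of step 17
Product: 31 (1R,3E,6S)-6-hydroxy-3,7-dimethyl-1-[(2R,3R)-2-ethenyl-4-methylidene-5-oxooxolan-3-yl]octa-3,7-dien-1-yl (2R,3S)-2,3-dimethyloxirane-2-carboxylate, via dihydroxy ester 30 (not isolated)
Conditions: HF·pyridine, pyridine, THF, 0 °C to rt; then PPTS (cat.), PhMe, rt
Reagents that add atoms: none
Why: Fluoride-mediated desilylation frees both hydroxyls and the C6-OH lactonises onto the conjugated methyl ester, the set C6/C7 configurations giving the trans-fused α-methylene-γ-butyrolactone (the glycidic ester oxirane tolerates the mild acid).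

Step 19
Reactants: 31 the lactone alcohol of step 18; 32 (2R)-2-methylbutanoic acid
Product: 33 (1R,3E,6S)-3,7-dimethyl-6-{[(2R)-2-methylbutanoyl]oxy}-1-[(2R,3R)-2-ethenyl-4-methylidene-5-oxooxolan-3-yl]octa-3,7-dien-1-yl (2R,3S)-2,3-dimethyloxirane-2-carboxylate
Conditions: EDC·HCl, DMAP (cat.), CH2Cl2, 0 °C
Reagents that add atoms: none
Why: Steglich-type carbodiimide esterification of the only free (allylic C3) hydroxyl at low temperature keeps the α-stereocentre of the acid intact.

Step 20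
Reactants: 33 the triene diester of step 19
Product: 34 (1R)-1-[(2R,3R)-2-ethenyl-4-methylidene-5-oxooxolan-3-yl]-2-[(2R,3R)-2-methyl-3-{(2S)-3-methyl-2-{[(2R)-2-methylbutanoyl]oxy}but-3-en-1-yl}oxiran-2-yl]ethyl (2R,3S)-2,3-dimethyloxirane-2-carboxylate
Conditions: Shi ketone (1,2:4,5-di-O-isopropylidene-D-erythro-2,3-hexodiulo-2,6-pyranose, from D-fructose), Oxone (2KHSO5·KHSO4·K2SO4), NaHCO3, MeCN/DMM/aq Na2EDTA, 0 °C
Reagents that add atoms: potassium peroxymonosulfate (active salt of Oxone), [K+].[O-]S(=O)(=O)OO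
Why: Shi asymmetric epoxidation: the chiral dioxirane attacks only the electron-rich trisubstituted C1=C10 olefin and, by reagent control, the D-fructose-derived ketone gives the (R,R)-epoxide (1R,10R), while the near-neutral buffer spares the α-methylene lactone.

Step 21
Reactants: 34 the diepoxy diene of step 20
Product: 35 target CNP0265335.3
Conditions: second-generation Hoveyda–Grubbs catalyst RuCl2(H2IMes)(=CH-C6H4-2-OiPr) (20 mol %), PhMe (0.5 mM), 80 °C
Reagents that add atoms: none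
Why: Ring-closing metathesis of the C5 vinyl with the C4 isopropenyl group closes the ten-membered ring with loss of ethene, the trans-lactone and trans-oxirane pre-organising the chain and ring strain favouring the cis (Z) ring olefin.

**Compound list**

1 | methacrolein (2-methylprop-2-enal) | C=C(C)C=O | starting material
2 | propargyl bromide (3-bromoprop-1-yne) | C#CCBr | starting material
3 | allenylzinc bromide | C=C=C[Zn]Br | intermediate (not isolated)
4 | rac-2-methylhex-1-en-5-yn-3-ol | C=C(C)C(O)CC#C | intermediate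
5 | (3S)-2-methylhex-1-en-5-yn-3-ol | C=C(C)[C@@H](O)CC#C | intermediate
6 | tert-butyldimethyl{[(3S)-2-methylhex-1-en-5-yn-3-yl]oxy}silane | C=C(C)[C@@H](O[Si](C)(C)C(C)(C)C)CC#C | intermediate
7 | oxirane (ethylene oxide) | C1CO1 | starting material
8 | [(4S)-4-[(tert-butyldimethylsilyl)oxy]-5-methylhex-5-en-1-yn-1-yl]lithium | [Li]C#CC[C@H](O[Si](C)(C)C(C)(C)C)C(C)=C | intermediate (not isolated)
9 | (6S)-6-[(tert-butyldimethylsilyl)oxy]-7-methyloct-7-en-3-yn-1-ol | OCCC#CC[C@H](O[Si](C)(C)C(C)(C)C)C(C)=C | intermediate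
10 | (3Z,6S)-6-[(tert-butyldimethylsilyl)oxy]-7-methyl-3-(tributylstannyl)octa-3,7-dien-1-ol | OCC/C([Sn](CCCC)(CCCC)CCCC)=C/C[C@H](O[Si](C)(C)C(C)(C)C)C(C)=C | intermediate
11 | (3E,6S)-6-[(tert-butyldimethylsilyl)oxy]-3,7-dimethylocta-3,7-dien-1-ol | OCC/C(C)=C/C[C@H](O[Si](C)(C)C(C)(C)C)C(C)=C | intermediate
12 | (3E,6S)-6-[(tert-butyldimethylsilyl)oxy]-3,7-dimethylocta-3,7-dienal | O=CC/C(C)=C/C[C@H](O[Si](C)(C)C(C)(C)C)C(C)=C | intermediate
13 | methyl propiolate | C#CC(=O)OC | starting material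
14 | acrolein | C=CC=O | starting material
15 | lithiated methyl propiolate (lithium 3-methoxy-3-oxoprop-1-yn-1-ide) | [Li]C#CC(=O)OC | intermediate (not isolated)
16 | rac-methyl 4-hydroxyhex-5-en-2-ynoate | C=CC(O)C#CC(=O)OC | intermediate
17 | sodium 2,2-bis(2-methoxyethoxy)-3-(methoxycarbonyl)-5-ethenyl-1-oxa-2-aluminacyclopent-3-en-2-uide | [Na+].COCCO[Al-]1(OCCOC)OC(C=C)C=C1C(=O)OC | intermediate (not isolated)
18 | rac-methyl (2Z)-4-hydroxy-2-iodohexa-2,5-dienoate | COC(=O)/C(I)=C/C(O)C=C | intermediate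
19 | methyl (2Z,4R)-4-hydroxy-2-iodohexa-2,5-dienoate | COC(=O)/C(I)=C/[C@H](O)C=C | intermediate
20 | methyl (2Z,4R)-4-[(tert-butyldimethylsilyl)oxy]-2-iodohexa-2,5-dienoate | COC(=O)/C(I)=C/[C@H](O[Si](C)(C)C(C)(C)C)C=C | intermediate
21 | methyl (2E,4R)-4-[(tert-butyldimethylsilyl)oxy]-2-(hydroxymethyl)hexa-2,5-dienoate | COC(=O)/C(CO)=C/[C@H](O[Si](C)(C)C(C)(C)C)C=C | intermediate
22 | methyl (2Z,4R)-2-(bromomethyl)-4-[(tert-butyldimethylsilyl)oxy]hexa-2,5-dienoate | COC(=O)/C(CBr)=C/[C@H](O[Si](C)(C)C(C)(C)C)C=C | intermediate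
23 | (2E)-2-methylbut-2-en-1-ol | C/C=C(\C)CO | starting material
24 | [(2S,3S)-2,3-dimethyloxiran-2-yl]methanol | OC[C@]1(C)O[C@H]1C | intermediate
25 | (2R,3S)-2,3-dimethyloxirane-2-carboxylic acid | OC(=O)[C@]1(C)O[C@H]1C | intermediate
26 | allylindium from 22 (monovalent indium in place of bromine) | COC(=O)/C(C[In])=C/[C@H](O[Si](C)(C)C(C)(C)C)C=C | intermediate (not isolated)
27 | methyl (3R,4R,6E,9S)-9-[(tert-butyldimethylsilyl)oxy]-3-[(1R)-1-[(tert-butyldimethylsilyl)oxy]prop-2-en-1-yl]-4-hydroxy-6,10-dimethyl-2-methylideneundeca-6,10-dienoate | COC(=O)C(=C)[C@@H]([C@H](O[Si](C)(C)C(C)(C)C)C=C)[C@H](O)C/C(C)=C/C[C@H](O[Si](C)(C)C(C)(C)C)C(C)=C | intermediate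
28 | (2R,3S)-2,3-dimethyloxirane-2-carboxylic 2,4,6-trichlorobenzoic anhydride | O=C(OC(=O)[C@]1(C)O[C@H]1C)c1c(Cl)cc(Cl)cc1Cl | intermediate (not isolated)
29 | methyl (3R,4R,6E,9S)-9-[(tert-butyldimethylsilyl)oxy]-3-[(1R)-1-[(tert-butyldimethylsilyl)oxy]prop-2-en-1-yl]-4-{[(2R,3S)-2,3-dimethyloxirane-2-carbonyl]oxy}-6,10-dimethyl-2-methylideneundeca-6,10-dienoate | COC(=O)C(=C)[C@@H]([C@H](O[Si](C)(C)C(C)(C)C)C=C)[C@H](OC(=O)[C@]1(C)O[C@H]1C)C/C(C)=C/C[C@H](O[Si](C)(C)C(C)(C)C)C(C)=C | intermediate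
30 | methyl (3S,4R,6E,9S)-4-{[(2R,3S)-2,3-dimethyloxirane-2-carbonyl]oxy}-9-hydroxy-3-[(1R)-1-hydroxyprop-2-en-1-yl]-6,10-dimethyl-2-methylideneundeca-6,10-dienoate | COC(=O)C(=C)[C@@H]([C@H](O)C=C)[C@H](OC(=O)[C@]1(C)O[C@H]1C)C/C(C)=C/C[C@H](O)C(C)=C | intermediate (not isolated)
31 | (1R,3E,6S)-6-hydroxy-3,7-dimethyl-1-[(2R,3R)-2-ethenyl-4-methylidene-5-oxooxolan-3-yl]octa-3,7-dien-1-yl (2R,3S)-2,3-dimethyloxirane-2-carboxylate | C=C1C(=O)O[C@H](C=C)[C@H]1[C@H](OC(=O)[C@]2(C)O[C@H]2C)C/C(C)=C/C[C@H](O)C(C)=C | intermediate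
32 | (2R)-2-methylbutanoic acid | CC[C@@H](C)C(=O)O | starting material
33 | (1R,3E,6S)-3,7-dimethyl-6-{[(2R)-2-methylbutanoyl]oxy}-1-[(2R,3R)-2-ethenyl-4-methylidene-5-oxooxolan-3-yl]octa-3,7-dien-1-yl (2R,3S)-2,3-dimethyloxirane-2-carboxylate | C=C1C(=O)O[C@H](C=C)[C@H]1[C@H](OC(=O)[C@]2(C)O[C@H]2C)C/C(C)=C/C[C@H](OC(=O)[C@H](C)CC)C(C)=C | intermediate
34 | (1R)-1-[(2R,3R)-2-ethenyl-4-methylidene-5-oxooxolan-3-yl]-2-[(2R,3R)-2-methyl-3-{(2S)-3-methyl-2-{[(2R)-2-methylbutanoyl]oxy}but-3-en-1-yl}oxiran-2-yl]ethyl (2R,3S)-2,3-dimethyloxirane-2-carboxylate | C=C1C(=O)O[C@H](C=C)[C@H]1[C@H](OC(=O)[C@]2(C)O[C@H]2C)C[C@@]3(C)O[C@@H]3C[C@H](OC(=O)[C@H](C)CC)C(C)=C | intermediate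
35 | target CNP0265335.3: (1R,3S,6R,7R,8R,10R)-1,10-epoxy-8-{[(2R,3S)-2,3-dimethyloxirane-2-carbonyl]oxy}-3-{[(2R)-2-methylbutanoyl]oxy}germacra-4Z,11(13)-dien-12,6-olide | C=C1C(=O)O[C@@H]2/C=C(/C)[C@@H](OC(=O)[C@H](C)CC)C[C@H]3O[C@]3(C)C[C@@H](OC(=O)[C@]3(C)O[C@H]3C)[C@@H]12 | target

**Totals and risks**

Total step count: 21. Longest linear sequence: 13 steps (steps 1–7, then 16–21). The two kinetic resolutions (steps 2 and 10) cap those steps at about 45 % yield each.

Steps most likely to fail: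

Step 5 (trans-hydrostannation). The directing hydroxyl is homopropargylic, so tin may not go cleanly to C10. The fallback sets out from 6 and comes back at 11. Deprotonation of 6 with n-BuLi and methylation with MeI gives tert-butyldimethyl{[(3S)-2-methylhept-1-en-5-yn-3-yl]oxy}silane F1. Hydrozirconation with Cp2Zr(H)Cl, which settles zirconium on the less hindered methyl-bearing carbon, followed by iodinolysis gives tert-butyl{[(3S,5E)-6-iodo-2-methylhepta-1,5-dien-3-yl]oxy}dimethylsilane F2. Iodine–lithium exchange (t-BuLi, Et2O, −78 °C) and BF3·OEt2-assisted opening of oxirane 7 then give 11 directly, so the olefin geometry comes from a syn-hydrometalation instead of a directed trans-addition.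

Step 16 (indium allylation). The allylmetal could lose the δ-silyloxy group by 1,4-elimination, the facial control from C6 could be modest, and 27 could close prematurely to the cis-8,12-lactone. The fallback sets out from 22 and comes back at 27. Palladium-catalysed borylation of 22 (B2pin2, Pd2(dba)3, DMSO) gives methyl (2E,4R)-4-[(tert-butyldimethylsilyl)oxy]-2-[(4,4,5,5-tetramethyl-1,3,2-dioxaborolan-2-yl)methyl]hexa-2,5-dienoate F3. This isolable, configurationally defined allylboronate cannot eliminate; warmed with 12 in toluene it adds through a closed chair transition state (the γ-substituent cis to the CH2B arm gives 7,8-syn), and mild aqueous work-up of the borate gives 27.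

Step 21 (ring-closing metathesis). A 1,1-disubstituted olefin next to an acyloxy group has to close a ten-membered ring to a trisubstituted Z-olefin; oligomers or E/Z mixtures are possible. The fallback sets out from 31 and comes back at 35, closing the ring on the free allylic alcohol, which is less hindered and is known to speed up ruthenium metathesis. Shi epoxidation of 31 under the step 20 conditions gives (1R)-2-[(2R,3R)-3-[(2S)-2-hydroxy-3-methylbut-3-en-1-yl]-2-methyloxiran-2-yl]-1-[(2R,3R)-2-ethenyl-4-methylidene-5-oxooxolan-3-yl]ethyl (2R,3S)-2,3-dimethyloxirane-2-carboxylate F4, which must be kept away from acid to avoid 3,10-ether formation. Metathesis with the same catalyst gives (1R,3S,6R,7R,8R,10R)-1,10-epoxy-3-hydroxy-8-{[(2R,3S)-2,3-dimethyloxirane-2-carbonyl]oxy}germacra-4Z,11(13)-dien-12,6-olide F5, and EDC·HCl/DMAP esterification with 32 gives 35.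

**Further compounds**

F1 | step 5 | tert-butyldimethyl{[(3S)-2-methylhept-1-en-5-yn-3-yl]oxy}silane | CC#CC[C@H](O[Si](C)(C)C(C)(C)C)C(C)=C
F2 | step 5 | tert-butyl{[(3S,5E)-6-iodo-2-methylhepta-1,5-dien-3-yl]oxy}dimethylsilane | C/C(I)=C\C[C@H](O[Si](C)(C)C(C)(C)C)C(C)=C
F3 | step 16 | methyl (2E,4R)-4-[(tert-butyldimethylsilyl)oxy]-2-[(4,4,5,5-tetramethyl-1,3,2-dioxaborolan-2-yl)methyl]hexa-2,5-dienoate | COC(=O)/C(CB1OC(C)(C)C(C)(C)O1)=C/[C@H](O[Si](C)(C)C(C)(C)C)C=C
F4 | step 21 | (1R)-2-[(2R,3R)-3-[(2S)-2-hydroxy-3-methylbut-3-en-1-yl]-2-methyloxiran-2-yl]-1-[(2R,3R)-2-ethenyl-4-methylidene-5-oxooxolan-3-yl]ethyl (2R,3S)-2,3-dimethyloxirane-2-carboxylate | C=C1C(=O)O[C@H](C=C)[C@H]1[C@H](OC(=O)[C@]2(C)O[C@H]2C)C[C@@]3(C)O[C@@H]3C[C@H](O)C(C)=C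
F5 | step 21 | (1R,3S,6R,7R,8R,10R)-1,10-epoxy-3-hydroxy-8-{[(2R,3S)-2,3-dimethyloxirane-2-carbonyl]oxy}germacra-4Z,11(13)-dien-12,6-olide | C=C1C(=O)O[C@@H]2/C=C(/C)[C@@H](O)C[C@H]3O[C@]3(C)C[C@@H](OC(=O)[C@]3(C)O[C@H]3C)[C@@H]12
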